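- Adding Z, J and L in each reading is the easy step: if these species merely turn into one another, the sum stays at 100%.

| flask | Z | Q | remark | time |
|---|---|---|---|---|
| grey | 49 mM | 0.66 mM | run made earlier |  |
| teal | 49 mM | 1.5 mM | run made earlier |  |
| ochre | 74 mM | 0.98 mM | run made earlier |  |
| flask | 49 mM | 0.980 mM |  | 20 min |

| run | time / min | Z / % | J / % | L / % |
|---|---|---|---|---|
| grey | 6.00 | 21.7 | 49.8 | 27.9 |
| grey | 12.0 | 20.2 | 54.5 | 25.6 |
| grey | 20.0 | 17.8 | 56.3 | 24.6 |
| grey | 25.0 | 17.6 | 55.8 | 25.6 |
| teal | 6.00 | 20.1 | 50.0 | 27.2 |
| teal | 12.0 | 19.6 | 54.4 | 25.3 |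
| teal | 20.0 | 17.5 | 52.7 | 24.5 |
| teal | 25.0 | 19.8 | 55.1 | 24.5 |
| ochre | 2.00 | 35.7 | 30.8 | 30.3 |
| ochre | 4.00 | 24.1 | 47.0 | 29.8 |
| ochre | 10.0 | 19.9 | 53.5 | 24.1 |
| ochre | 25.0 | 19.7 | 55.9 | 24.9 |

(scatter of a reading: 1 percentage point)

- the reaction counts as stopped when no species that holds the Z changes by six tenths of a point or more over the second half of the time

- at 20 min, what has stopped the reaction, if anything has (forward and back rates have come level / it is still moving / all of Z has reacted)
- conversion of Z at 20 min
- amount of J at 20 min, in percent of the Z charged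
- amount of L at 20 min, in percent of the Z charged

- Averaged over its 4 readings, that sum falls short by 0.65 percentage points in grey, 2.3 points in teal and 1.1 points in ochre, each mean with a scatter of 0.87 points.
- For the new flask, starting Q over starting Z is 2.00%; this ratio m, the toll, is the share of the Z charged that leaves the three species if each Q removes one Z.
- The objection is that the shortfalls may be scatter. The tolls of grey, teal and ochre are 1.35%, 3.06% and 1.32%; teal has the highest toll and the largest shortfall, which favours the toll without proving it.
- A second objection is that Q may shift the mix. Yet teal holds 2.27 times the Q of grey, and their J readings at 25.0 min are 55.1% and 55.8%.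
- Has the mix stopped? Grey's J goes from 56.3% at 20.0 min to 55.8% at 25.0 min, inside the scatter, with Z still at 17.6%: in grey, forward and back rates look level. The new flask, with more Q than grey and less than teal, is expected to have done the same by 20 min.
- Pooling the last readings of the three runs, Z, J and L hold 19.1%, 55.8% and 25.1% of their sum. Multiplying by one minus the toll gives my estimate for the flask: conversion 81.3%, J 54.7%, L 24.6%.
- The forecast, reasoning that “A common endpoint independent of Q and Z points to true equilibrium among isomer-like species”, says that forward and back rates have come level, with conversion 81%, J 55% and L 25%.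
- In the flask at 20 min, forward and back rates have come level, with conversion 81.3%, J 54.3% and L 25.0%.

    Z ⇌ J (K = 2.90, k = 0.00330 s⁻¹)
    J ⇌ L (K = 0.460, k = 0.00240 s⁻¹)
    L ⇌ Z (k = 0.00590 s⁻¹)
    Z + Q → G (k = 2.00 M⁻¹ s⁻¹)

- In the flask at 20.0 min, G stands at 2.00% against the toll of 2.00%, and Q, the limiting reagent of that loss, at 0% of its charge. The same flask read at 5.0 min tests the toll apart from the mix. The toll leaves 98.0% for Z, J and L, and that reading holds Z 22.1%, J 48.1% and L 27.7%, together 97.9%, with G at 2.00% and Q at 0%. The toll is paid there, yet J lies 6.2 points under its 54.3% at 20.0 min.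

All runs are simulated with constants of no real substance; scatter was added.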